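Target in the east flask can form by one candidate step, dissolved substrate meeting coupling partner, and the solid substrate, the limiting reagent, has to enter solution first.

| flask | solid substrate | coupling partner | remark | time |
|---|---|---|---|---|
| east | 20 mM | 2.5 equiv | the very flask that is asked about, followed so far |  |
| west | 10 mM | 2.5 equiv | run made earlier |  |
| flask | 20 mM | 2.50 equiv |  | 80 min |

- east (time / min: target / %, solid substrate / %): 0.833: 0, 90.8; 2.00: 1.3, 79.6; 4.00: 3.0, 65.3; 6.00: 5.7, 55.1; 8.00: 8.1, 49.2; 12.0: 18.3, 35.8; 15.0: 21.2, 28.9
- west (time / min: target / %, solid substrate / %): 2.50: 0.8, 52.2; 4.00: 2.9, 31.5; 6.00: 6.3, 13.3; 10.0: 12.0, 0.8; 15.0: 20.1, 1.1; 20.0: 27.5, 0; 30.0: 38.1, 0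

(scatter of a reading: 1 percentage point)

- as a solid, counted per litre of solution: solid substrate
- the numbers in the tables scatter by 1 percentage point (one standard deviation)
- candidate steps: dissolved substrate + coupling partner -> target; coupling partner -> side product; solid substrate <-> dissolved substrate
- at the start none of the solid substrate is in solution

* target at 80 min, in percent of the solid substrate charged
* the change that raises the amount of target at 80 min, in percent of the solid substrate charged most ("none" if none brings more than 2 percentage points) (winter / dusk / autumn / none)
* amount of target at 80 min, in percent of the solid substrate charged, after winter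

- winter: doubling the amount of coupling partner, all else as stated
- dusk: doubling the dissolution coefficient of the solid substrate, all else as stated
- autumn: doubling the solubility of the solid substrate, all else as stated

We build the east flask one process at a time, and we first need the main step. The west solid reads 0.8% at 10.0 min, so from there on the west substrate is in solution. Its share not yet target falls from 88.0% to 61.9% by 30.0 min, with a mean c(coupling partner) of 22.5 mM. That gives 7.82 × 10⁻⁴ mM⁻¹ min⁻¹ as the pairing constant, the share of dissolved substrate turned to target per minute and per mM of coupling partner.

With the whole east charge dissolved at the start, this step by itself gives 90.2% target at 80 min.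

Now we add dissolution. At 15.0 min the east readings leave c(dissolved substrate) at 9.98 mM. Held there, with the partner at 45.8 mM, the pairing constant gives 0.357 mM min⁻¹ of target, close to the 0.374 mM min⁻¹ the east readings show. The remaining solid then lasts until about 31.2 min. Joining the decay from there gives 87.1%, which is 3.1 percentage points lower. The third process, coupling partner to side product, stays out of our reckoning, since no partner was measured. We commit to 87.1%, perhaps slightly less.

The forecast says 76%, between 69% and 83%, names winter as the best change, and gives 95% after it, between 90% and 98%. Its ground is “Dissolution is not limiting late on”. Our figure lies above its range.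

The east flask gives 87.3%, and winter is the best change, worth 12 points against 2.7 points for autumn and 1.2 points for dusk, reaching 99.1%.

    dissolved substrate + coupling partner → target (k = 0.844 L mol⁻¹ min⁻¹)
    coupling partner → side product (k = 0.00109 min⁻¹)
    solid substrate ⇌ dissolved substrate, rate k3*(cs3 - [dissolved substrate]) while solid is left; crystals form when [dissolved substrate] > cs3 (solubility = 12.0 mM, k = 0.207 min⁻¹)

With 5.0 mM of solid substrate, a neighbour flask keeps a mean partner of 10.8 mM, and the pairing constant gives 49.1% target; it holds 50.4%. The east flask is not at rest at 80 min. It still has 12.7% dissolved substrate, with a pseudo-first-order half-life of 28 min by the step to target at that time. By 800 min target reaches >99.9%, while side product climbs from 3.26 mM to 17.9 mM and coupling partner falls from 59% to 24.3% of its charge.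

(The readings were generated by integration for an exercise, noise included.)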